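**Retrosynthetic overview**
1. The thioacetate comes last, from primary chloride 16 by SN2 with KSAc.
2. The C1′–C2′ (sp3–sp2) bond is made by Stille coupling of bromomethyl-γ-pyrone 8 with (E)-vinylstannane 15, each with 14 non-hydrogen atoms in the parent halide.
3. Bromide 8 comes from lateral bromination of dimethylpyrone 7, which comes from O-methylation of hydroxy-α-pyrone 6, made by lactonisation of diketo ester 5 (methyl methoxyacetate + propanoyl chloride + an acetyl Weinreb amide).
4. Stannane 15 comes from vinyl iodide 14, made by Zr-catalysed methylalumination of 11-chloroundec-1-yne, itself from oct-1-yne + oxetane via an alkyne zipper.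
5. Ring order: there is one ring. It is closed in step 3 as the α-pyrone and converted to the γ-pyrone in step 4.

Assumption: the target has no stereocentres, so the only stereochemical element to control is the (E)-trisubstituted alkene.

**Pyrone fragment**

Step 1
Reactants: 1 methyl methoxyacetate; 2 propanoyl chloride
Product: 3 methyl 2-methoxy-3-oxopentanoate (racemic)
Conditions: 1 (2.0 equiv), LiHMDS (2.1 equiv), THF, −78 °C; then 2 (1.0 equiv), −78 °C; AcOH quench
Reagents that add atoms: none
Why: Crossed Claisen condensation (C-acylation of the preformed ester enolate); the second equivalent of enolate absorbs the acidic β-keto ester product and prevents double acylation.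

Step 2
Reactants: 3; 4 N-methoxy-N-methylacetamide
Product: 5 methyl 2-methoxy-4-methyl-3,5-dioxohexanoate (keto/enol and diastereomer mixture, used crude)
Conditions: LDA (2.2 equiv), THF, −78 → 0 °C; then 4 (1.1 equiv), −78 → 0 °C; aq. NH4Cl
Reagents that add atoms: none
Why: Weiler-type β-keto ester dianion reacts at its more nucleophilic γ-carbon, and the Weinreb amide stops at the ketone stage through its stable tetrahedral chelate.

Step 3
Reactants: 5
Product: 6 4-hydroxy-3-methoxy-5,6-dimethyl-2H-pyran-2-one
Conditions: DBU (2 equiv), toluene, 80 °C; then 1 M HCl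
Reagents that add atoms: none
Why: Base-mediated enol-lactonisation, in which the C5 enolate oxygen attacks the methyl ester and expels MeOH to close the six-membered 4-hydroxy-α-pyrone.

Step 4
Reactants: 6
Product: 7 2,3-dimethoxy-5,6-dimethyl-4H-pyran-4-one
Conditions: MeOTf (1.5 equiv), CH2Cl2, 0 °C → rt; then sat. aq. NaHCO3
Reagents that add atoms: methyl triflate, COS(=O)(=O)C(F)(F)F
Why: Kinetic O-methylation by a hard methylating agent occurs at the lactone carbonyl oxygen of the neutral hydroxypyranone, and proton loss from the resulting pyrylium gives the 2-methoxy-γ-pyrone.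

Step 5
Reactants: 7
Product: 8 6-(bromomethyl)-2,3-dimethoxy-5-methyl-4H-pyran-4-one
Conditions: LiHMDS (1.1 equiv), THF, −78 °C, 30 min; cannulate into BrCCl2CCl2Br (1.5 equiv), THF, −78 °C; aq. NH4Cl
Reagents that add atoms: 1,2-dibromotetrachloroethane, BrC(Cl)(Cl)C(Cl)(Cl)Br
Why: Lateral (vinylogous) deprotonation occurs only at the C6 methyl, which is γ to the C4 carbonyl, and inverse-addition trapping with a Br+ donor gives the bromide while limiting self-alkylation.

**Side-chain fragment**

Step 6
Reactants: 9 oct-1-yne; 10 oxetane
Product: 11 undec-4-yn-1-ol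
Conditions: n-BuLi (1.0 equiv), THF, −78 °C; BF3·OEt2 (1.1 equiv); then 10 (1.2 equiv), −78 °C
Reagents that add atoms: none
Why: Yamaguchi-type BF3-promoted SN2 ring opening of oxetane by the lithium acetylide joins C8 and C3 into the C11 alkynol.

Step 7
Reactants: 11
Product: 12 undec-10-yn-1-ol
Conditions: KH (4 equiv), H2N(CH2)3NH2 (KAPA), 0 °C → rt; aq. NH4Cl
Reagents that add atoms: none
Why: Alkyne zipper isomerisation moves the triple bond along the chain to the only available terminus, where it is trapped irreversibly as the acetylide.

Step 8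
Reactants: 12
Product: 13 11-chloroundec-1-yne
Conditions: PPh3, NCS, CH2Cl2, 0 °C → rt
Reagents that add atoms: N-chlorosuccinimide, ClN1C(=O)CCC1=O
Why: Appel-type chlorination converts the primary alcohol by SN2 on the alkoxyphosphonium and leaves the terminal alkyne untouched.

Step 9
Reactants: 13
Product: 14 (E)-11-chloro-1-iodo-2-methylundec-1-ene
Conditions: AlMe3 (2.5 equiv), Cp2ZrCl2 (0.25 equiv), CH2Cl2, 0 °C → rt; then I2 (1.3 equiv), THF, −30 → 0 °C
Reagents that add atoms: trimethylaluminium, C[Al](C)C; iodine, II
Why: Negishi Zr-catalysed carboalumination adds Me and Al syn with Al at the terminus, and iodinolysis with retention gives the E-iodide with I cis to Me, which sets the alkene geometry; the remote primary chloride is inert.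

Step 10
Reactants: 14
Product: 15 tributyl[(1E)-11-chloro-2-methylundec-1-en-1-yl]stannane
Conditions: t-BuLi (2.1 equiv), Et2O, −78 °C, 20 min; Bu3SnCl (1.2 equiv), −78 °C → rt; Et3N-deactivated silica
Reagents that add atoms: tributyltin chloride, CCCC[Sn](Cl)(CCCC)CCCC
Why: Lithium–iodine exchange and stannylation both proceed with retention at the vinyl carbon, and the primary alkyl chloride does not exchange with t-BuLi at −78 °C.

**Coupling and completion**

Step 11
Reactants: 8 (1.0 equiv); 15 (1.2 equiv)
Product: 16 6-[(2E)-12-chloro-3-methyldodec-2-en-1-yl]-2,3-dimethoxy-5-methyl-4H-pyran-4-one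
Conditions: Pd2(dba)3 (2.5 mol %), AsPh3 (10 mol %), THF, 50 °C
Reagents that add atoms: none
Why: Stille sp3–sp2 cross-coupling: Pd(0) adds to the activated allylic-type C–Br bond and the alkenyl group transfers from tin with retention, under neutral conditions that leave the pyrone, the alkyl chloride and the skipped alkene position intact.

Step 12
Reactants: 16
Product: 17 lehualide C, S-[(10E)-12-(5,6-dimethoxy-3-methyl-4-oxo-4H-pyran-2-yl)-10-methyldodec-10-en-1-yl] ethanethioate
Conditions: KSAc (1.5 equiv), Bu4NI (0.1 equiv), DMF, 50 °C, Ar
Reagents that add atoms: potassium thioacetate, CC(=O)[S-].[K+]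
Why: SN2 displacement of the primary chloride by the soft, nearly non-basic thioacetate anion (iodide-catalysed) does not affect the methoxypyrone or isomerise the alkene.

**Compound list**
1 | methyl methoxyacetate | COCC(=O)OC | starting material
2 | propanoyl chloride | CCC(=O)Cl | starting material
3 | methyl 2-methoxy-3-oxopentanoate (racemic) | CCC(=O)C(OC)C(=O)OC | intermediate
4 | N-methoxy-N-methylacetamide | CC(=O)N(C)OC | starting material
5 | methyl 2-methoxy-4-methyl-3,5-dioxohexanoate (mixture) | CC(=O)C(C)C(=O)C(OC)C(=O)OC | intermediate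
6 | 4-hydroxy-3-methoxy-5,6-dimethyl-2H-pyran-2-one | COc1c(O)c(C)c(C)oc1=O | intermediate
7 | 2,3-dimethoxy-5,6-dimethyl-4H-pyran-4-one | COc1oc(C)c(C)c(=O)c1OC | intermediate
8 | 6-(bromomethyl)-2,3-dimethoxy-5-methyl-4H-pyran-4-one | COc1oc(CBr)c(C)c(=O)c1OC | intermediate
9 | oct-1-yne | CCCCCCC#C | starting material
10 | oxetane | C1COC1 | starting material
11 | undec-4-yn-1-ol | CCCCCCC#CCCCO | intermediate
12 | undec-10-yn-1-ol | OCCCCCCCCCC#C | intermediate
13 | 11-chloroundec-1-yne | ClCCCCCCCCCC#C | intermediate
14 | (E)-11-chloro-1-iodo-2-methylundec-1-ene | I/C=C(\C)CCCCCCCCCCl | intermediate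
15 | tributyl[(1E)-11-chloro-2-methylundec-1-en-1-yl]stannane | CCCC[Sn](CCCC)(CCCC)/C=C(\C)CCCCCCCCCCl | intermediate
16 | 6-[(2E)-12-chloro-3-methyldodec-2-en-1-yl]-2,3-dimethoxy-5-methyl-4H-pyran-4-one | COc1oc(C/C=C(\C)CCCCCCCCCCl)c(C)c(=O)c1OC | intermediate
17 | lehualide C | COc1oc(C/C=C(\C)CCCCCCCCCSC(C)=O)c(C)c(=O)c1OC | target

**Totals**
Total steps: 12. Longest linear sequence: 7 (steps 1–5, 11, 12; the side-chain arm 6–10, 11, 12 is also 7).

**Three steps most likely to fail**
- Step 5 (lateral bromination: dimerisation by self-alkylation, over-bromination). Fallback: carry the C6–CH2–O oxidation level from the start by acylating the dianion of 3 with PMBOCH2C(O)N(OMe)Me instead of 4. After the same cyclisation and O-methylation, remove PMB with DDQ and convert the alcohol to 8 with CBr4/PPh3.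
- Step 11 (Stille coupling: homocoupling or reduction of 8, slow transmetalation of the trisubstituted stannane). Fallback: invert the polarity. Transmetalate lithiated 7 to the zinc dienolate (ZnCl2) and perform a Pd-catalysed γ-alkenylation with vinyl iodide 14 (Pd(dba)2 with a bulky phosphine). This bypasses both 8 and 15.
- Step 2 (dianion γ-acylation: O-acylation, low conversion). Fallback: replace acylation by aldol addition of the same dianion to acetaldehyde, then oxidise the δ-hydroxy-β-keto ester with Dess–Martin periodinane to 5 before the DBU cyclisation.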